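**Plan**

- Retrosynthesis (ring numbered C1 = carbon bearing CH2OSO3H, C2 Br, C3 Br, C4 OSO3H, C5 OH, C6 H): the two S–O bonds are cut first, then the benzene ring at C4–C5 and C6–C1, with CO2 put back as a bridge between C1 and C4.
- Enabling feature: C1 (with its exocyclic carbon), C2–Br, C3–Br and C4–O are C6, C5, C4 and C3 of a 3-acyloxy-4,5-dibromo-2-pyrone-6-carboxylate; C5(O)–C6(H) are the two carbons of ethoxyacetylene, so the two neighbouring oxygens arrive already different (pivalate on C4, ethyl ether on C5).
- Forward: mucic acid is dehydrated to the pyrone ring, which is brominated and pivaloylated; cycloaddition with CO2 loss then builds the benzene ring, the only ring of the target; ether cleavage, silylation, hydride reduction, double sulfation and desilylation finish the route.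
- Stereochemistry: the target is achiral; the four stereocentres of mucic acid and the two bridgeheads of the transient cycloadduct are erased by aromatisation.

Key step: step 5

Remark: sulfate monoesters, the target included, are written as the neutral hydrogen sulfates of the given SMILES; in the flask they would be carried as pyridinium or sodium salts, and the acid form is released by H+ exchange at the end.

**Route**

Step 1
Reactants: 1 mucic acid (galactaric acid, meso)
Product: 2 3-acetoxy-2-oxo-2H-pyran-6-carboxylic acid
Conditions: Ac2O, NaOAc, 100 °C; then cold 2 M HCl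
Reagents that add atoms: acetic anhydride, CC(=O)OC(C)=O
Why: Exhaustive acetylation, δ-lactonisation and two base-induced β-eliminations (E1cB) of acetic acid turn the aldaric acid into the 2-pyrone, a known dehydrative aromatisation of mucic acid that removes all four stereocentres.

Step 2
Reactants: 2 3-acetoxy-2-oxo-2H-pyran-6-carboxylic acid
Product: 3 methyl 3-hydroxy-2-oxo-2H-pyran-6-carboxylate
Conditions: MeOH, H2SO4 (cat.), reflux
Reagents that add atoms: methanol, CO
Why: Fischer esterification of the acid and acid-catalysed transesterification of the enol acetate proceed together, and the pyrone lactone should survive acidic methanol as it does when coumalic acid is esterified.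

Step 3
Reactants: 3 methyl 3-hydroxy-2-oxo-2H-pyran-6-carboxylate
Product: 4 methyl 4,5-dibromo-3-hydroxy-2-oxo-2H-pyran-6-carboxylate
Conditions: Br2 (2.5 equiv), AcOH, 20 → 60 °C
Reagents that add atoms: bromine, BrBr
Why: Electrophilic halogenation of a hydroxypyrone: the enolic 3-OH sends the first bromine to C4 and the ring oxygen sends the second to C5, the only CH left, while the methyl ester blocks C6, where a free acid would undergo bromodecarboxylation.

Step 4
Reactants: 4 methyl 4,5-dibromo-3-hydroxy-2-oxo-2H-pyran-6-carboxylate
Product: 5 methyl 4,5-dibromo-3-(2,2-dimethylpropanoyloxy)-2-oxo-2H-pyran-6-carboxylate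
Conditions: PivCl, i-Pr2NEt, CH2Cl2, 0 °C
Reagents that add atoms: pivaloyl chloride, CC(C)(C)C(Cl)=O
Why: O-Acylation of the acidic enol with a non-nucleophilic base (which should spare the electrophilic C4–Br) caps the only protic site that the acid-sensitive ynol ether would attack; pivalate is chosen because it resists BBr3 and migrates slowly.

Step 5
Reactants: 5 methyl 4,5-dibromo-3-(2,2-dimethylpropanoyloxy)-2-oxo-2H-pyran-6-carboxylate; 6 ethoxyacetylene
Product: 8 methyl 2,3-dibromo-5-ethoxy-4-(2,2-dimethylpropanoyloxy)benzoate, via bridged lactone cycloadduct 7 (not isolated)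
Conditions: 6 (4 equiv), PhMe, 80 °C, sealed tube
Reagents that add atoms: none
Why: The pyrone, made electron-poor by its lactone carbonyl, the C6 ester and two bromines, acts as the diene of an inverse-electron-demand Diels–Alder reaction in which the nucleophilic terminal CH of 6 bonds to C6 slightly ahead of the bond from the ethoxy-bearing carbon to C3, giving the 2-oxabicyclo[2.2.2]octa-5,7-dien-3-one 7. Retro-Diels–Alder loss of CO2 from 7 should be spontaneous at this temperature because it creates the benzene ring without an oxidant; the closest known reactions are cycloadditions of ester- and halogen-substituted 2-pyrones with ynol ethers, ynamines and ketene acetals that give benzoates after CO2 loss. The carbocycle closes by an intermolecular suprafacial (4+2) cycloaddition that forms arene bonds C4–C5 and C6–C1. The two bridgehead stereocentres of racemic 7 are locked to each other by the bicycle and vanish on aromatisation, so no stereocontrol is needed. The one selectivity required is regiochemical (ethoxy carbon to C3): the ring holds the lactone carbonyl and ring oxygen coplanar with the diene, making C6 the δ-electrophilic terminus, whereas the exocyclic ester and pivalate, each pressed by a neighbouring bromine, are twisted out of conjugation and act by induction only, so the ester raises the electrophilicity of C6 without diverting the attack.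

Step 6
Reactants: 8 methyl 2,3-dibromo-5-ethoxy-4-(2,2-dimethylpropanoyloxy)benzoate
Product: 9 methyl 2,3-dibromo-5-hydroxy-4-(2,2-dimethylpropanoyloxy)benzoate
Conditions: BBr3 (3 equiv), CH2Cl2, −78 → 0 °C; ice-water quench
Reagents that add atoms: none
Why: Lewis-acid dealkylation of an aryl alkyl ether (bromide attacks the O-complexed ethyl group, SN2) frees the C5 phenol while the hindered pivalate and the methyl ester, cleaved only at higher temperature, should survive; the acidic work-up avoids base-induced O→O acyl migration.

Step 7
Reactants: 9 methyl 2,3-dibromo-5-hydroxy-4-(2,2-dimethylpropanoyloxy)benzoate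
Product: 10 methyl 2,3-dibromo-4-(2,2-dimethylpropanoyloxy)-5-(triisopropylsilyloxy)benzoate
Conditions: TIPSOTf, 2,6-lutidine, CH2Cl2, −78 → 0 °C
Reagents that add atoms: triisopropylsilyl trifluoromethanesulfonate, CC(C)[Si](OS(=O)(=O)C(F)(F)F)(C(C)C)C(C)C
Why: Silylation with a silyl triflate and a weak hindered base is fast at −78 °C and should trap the C5 phenol before the 1,2-acyl shift that a free phenoxide would allow; the bulky TIPS ether withstands hydride and sulfation and is removed by fluoride.

Step 8
Reactants: 10 methyl 2,3-dibromo-4-(2,2-dimethylpropanoyloxy)-5-(triisopropylsilyloxy)benzoate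
Product: 11 [2,3-dibromo-4-hydroxy-5-(triisopropylsilyloxy)phenyl]methanol
Conditions: i-Bu2AlH (6 equiv), CH2Cl2, −78 → −20 °C; aq. potassium sodium tartrate
Reagents that add atoms: none
Why: Hydride reduction of both esters turns the benzoate into the benzylic alcohol and the pivalate into the free C4 phenol in one operation, leaving aryl bromides and the silyl ether intact; if the silyl group should shuttle between the catechol oxygens, it rests on the less acidic, less hindered C5 oxygen, as wanted.

Step 9
Reactants: 11 [2,3-dibromo-4-hydroxy-5-(triisopropylsilyloxy)phenyl]methanol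
Product: 12 [2,3-dibromo-4-(sulfooxy)-5-(triisopropylsilyloxy)phenyl]methyl hydrogen sulfate
Conditions: SO3·pyridine (8 equiv), DMF, 0 → 30 °C
Reagents that add atoms: sulfur trioxide–pyridine complex, [O-]S(=O)(=O)[n+]1ccccc1
Why: O-Sulfation with an SO3–amine complex esterifies the primary alcohol and the C4 phenol while C5–O stays masked; a large excess of reagent is meant to keep the half-sulfated 4-hydroxybenzyl sulfate, a potential quinone methide source, short-lived.

Step 10
Reactants: 12 [2,3-dibromo-4-(sulfooxy)-5-(triisopropylsilyloxy)phenyl]methyl hydrogen sulfate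
Product: 13 2,3-dibromo-5-hydroxy-4-(sulfooxy)benzyl hydrogen sulfate (CNP0301961.0)
Conditions: HF·pyridine, pyridine, DMF, 0 → 20 °C; then Dowex 50W (H+ form), H2O, 0 °C
Reagents that add atoms: none
Why: Fluoride-induced desilylation in buffered HF·pyridine cleaves the aryl silyl ether without touching sulfate monoesters, which tolerate fluoride and weak acid at this temperature, and brief proton exchange on a sulfonic acid resin gives the acid form.

**Compound list**

1 | mucic acid (galactaric acid, meso) | OC(=O)[C@H](O)[C@@H](O)[C@@H](O)[C@H](O)C(=O)O | starting material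
2 | 3-acetoxy-2-oxo-2H-pyran-6-carboxylic acid | CC(=O)OC1=CC=C(C(=O)O)OC1=O | intermediate
3 | methyl 3-hydroxy-2-oxo-2H-pyran-6-carboxylate | COC(=O)C1=CC=C(O)C(=O)O1 | intermediate
4 | methyl 4,5-dibromo-3-hydroxy-2-oxo-2H-pyran-6-carboxylate | COC(=O)C1=C(Br)C(Br)=C(O)C(=O)O1 | intermediate
5 | methyl 4,5-dibromo-3-(2,2-dimethylpropanoyloxy)-2-oxo-2H-pyran-6-carboxylate | COC(=O)C1=C(Br)C(Br)=C(OC(=O)C(C)(C)C)C(=O)O1 | intermediate
6 | ethoxyacetylene | CCOC#C | starting material
7 | methyl 7,8-dibromo-4-(2,2-dimethylpropanoyloxy)-5-ethoxy-3-oxo-2-oxabicyclo[2.2.2]octa-5,7-diene-1-carboxylate (racemic, one enantiomer drawn, bridgeheads fixed by the bicycle; not isolated) | COC(=O)[C@@]12OC(=O)[C@@](OC(=O)C(C)(C)C)(C(Br)=C1Br)C(OCC)=C2 | intermediate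
8 | methyl 2,3-dibromo-5-ethoxy-4-(2,2-dimethylpropanoyloxy)benzoate | CCOc1cc(C(=O)OC)c(Br)c(Br)c1OC(=O)C(C)(C)C | intermediate
9 | methyl 2,3-dibromo-5-hydroxy-4-(2,2-dimethylpropanoyloxy)benzoate | COC(=O)c1cc(O)c(OC(=O)C(C)(C)C)c(Br)c1Br | intermediate
10 | methyl 2,3-dibromo-4-(2,2-dimethylpropanoyloxy)-5-(triisopropylsilyloxy)benzoate | COC(=O)c1cc(O[Si](C(C)C)(C(C)C)C(C)C)c(OC(=O)C(C)(C)C)c(Br)c1Br | intermediate
11 | [2,3-dibromo-4-hydroxy-5-(triisopropylsilyloxy)phenyl]methanol | OCc1cc(O[Si](C(C)C)(C(C)C)C(C)C)c(O)c(Br)c1Br | intermediate
12 | [2,3-dibromo-4-(sulfooxy)-5-(triisopropylsilyloxy)phenyl]methyl hydrogen sulfate | O=S(=O)(O)OCc1cc(O[Si](C(C)C)(C(C)C)C(C)C)c(OS(=O)(=O)O)c(Br)c1Br | intermediate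
13 | 2,3-dibromo-5-hydroxy-4-(sulfooxy)benzyl hydrogen sulfate | O=S(=O)(O)OCc1cc(O)c(OS(=O)(=O)O)c(Br)c1Br | target

**Count**

Total steps: 10. Longest linear sequence: 10 steps, from mucic acid (1) to 13.

**Steps most likely to fail**

Step 5. The cycloaddition may be slower than the thermal fragmentation of the ynol ether to ketene. The first bond may also form at C3 instead of C6, because both diene termini carry an acyloxy and an alkoxycarbonyl group and the bias rests on conformation alone; this would place the ethoxy group next to the ester carbon. The fallback sets out from 5 and uses 1,1-diethoxyethene in toluene at 20–60 °C, a more nucleophilic and more strongly polarised partner that needs no heating and adds in two polar stages starting at the carbon activated by the lactone carbonyl. It should give the bridged lactone methyl 7,8-dibromo-5,5-diethoxy-4-(2,2-dimethylpropanoyloxy)-3-oxo-2-oxabicyclo[2.2.2]oct-7-ene-1-carboxylate F1, which loses CO2 on gentle warming to methyl 2,3-dibromo-5,5-diethoxy-4-(2,2-dimethylpropanoyloxy)cyclohexa-1,3-diene-1-carboxylate F2. Acid-catalysed elimination of ethanol (cat. TsOH) then aromatises F2, and the route is rejoined at 8.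

Step 3. After fast bromination at C4 the ring may resist a second substitution at C5, which lies next to the ester, or excess bromine may attack C4 again (ipso) and oxidise the enol. The fallback sets out from 3 and moves the second bromine to the arene. One equivalent of N-bromosuccinimide (MeCN, 0 °C) should give methyl 4-bromo-3-hydroxy-2-oxo-2H-pyran-6-carboxylate F3, which is pivaloylated as in step 4 to methyl 4-bromo-3-(2,2-dimethylpropanoyloxy)-2-oxo-2H-pyran-6-carboxylate F4. Cycloaddition with 6 as in step 5 would pass through the bridged lactone methyl 8-bromo-4-(2,2-dimethylpropanoyloxy)-5-ethoxy-3-oxo-2-oxabicyclo[2.2.2]octa-5,7-diene-1-carboxylate F5 and give methyl 3-bromo-5-ethoxy-4-(2,2-dimethylpropanoyloxy)benzoate F6. Electrophilic aromatic bromination of F6 (Br2, iron powder, AcOH) is expected para to the ethoxy group, at C2 between bromine and ester, the position a second bromine takes in 5-bromovanillin-type arenes; this comes back to the route at 8.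

Step 9. The primary alcohol may be sulfated well before the hindered C4 phenol, and the half-sulfated 4-hydroxybenzyl sulfate may ionise to a quinone methide that is captured by pyridine or by another phenol, leading to oligomers. The fallback sets out from 11 and separates the two sulfations by chemoselectivity. Sulfur trioxide–trimethylamine with one equivalent of Et3N in aqueous acetonitrile at 20 °C, conditions under which only a phenoxide reacts and alcohols are inert, should give [2,3-dibromo-4-(hydroxymethyl)-6-(triisopropylsilyloxy)phenyl] hydrogen sulfate F7. This compound can no longer form a quinone methide, and sulfation of its benzylic alcohol (SO3·pyridine, DMF, 0 °C) comes back to the route at 12.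

**Further compounds**

F1 | step 5 | methyl 7,8-dibromo-5,5-diethoxy-4-(2,2-dimethylpropanoyloxy)-3-oxo-2-oxabicyclo[2.2.2]oct-7-ene-1-carboxylate (racemic) | COC(=O)[C@@]12OC(=O)[C@@](OC(=O)C(C)(C)C)(C(Br)=C1Br)C(OCC)(OCC)C2
F2 | step 5 | methyl 2,3-dibromo-5,5-diethoxy-4-(2,2-dimethylpropanoyloxy)cyclohexa-1,3-diene-1-carboxylate | COC(=O)C1=C(Br)C(Br)=C(OC(=O)C(C)(C)C)C(OCC)(OCC)C1
F3 | step 3 | methyl 4-bromo-3-hydroxy-2-oxo-2H-pyran-6-carboxylate | COC(=O)C1=CC(Br)=C(O)C(=O)O1
F4 | step 3 | methyl 4-bromo-3-(2,2-dimethylpropanoyloxy)-2-oxo-2H-pyran-6-carboxylate | COC(=O)C1=CC(Br)=C(OC(=O)C(C)(C)C)C(=O)O1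
F5 | step 3 | methyl 8-bromo-4-(2,2-dimethylpropanoyloxy)-5-ethoxy-3-oxo-2-oxabicyclo[2.2.2]octa-5,7-diene-1-carboxylate (racemic) | COC(=O)[C@@]12OC(=O)[C@@](OC(=O)C(C)(C)C)(C(Br)=C1)C(OCC)=C2
F6 | step 3 | methyl 3-bromo-5-ethoxy-4-(2,2-dimethylpropanoyloxy)benzoate | CCOc1cc(C(=O)OC)cc(Br)c1OC(=O)C(C)(C)C
F7 | step 9 | [2,3-dibromo-4-(hydroxymethyl)-6-(triisopropylsilyloxy)phenyl] hydrogen sulfate | OCc1cc(O[Si](C(C)C)(C(C)C)C(C)C)c(OS(=O)(=O)O)c(Br)c1Br
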